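**Plan**
- **Numbering and enabling feature:** Eudesmane numbering is used; ring A is C1–C5 plus C10, ring B is C5–C10. In ring B the C8 carbonyl lies β to the quaternary fusion carbon C10, across the lone methylene C9. C8–C9–C10 is therefore read as an opened cyclopropanol, and C10 as a tertiary β-keto radical.
- **Retrosynthetic cuts, in order:** O4–acetyl; O3–acyl; C3–H (back to the ketone); C2–C3 (Dieckmann); C10–C1 together with re-closure of C8–C10 (ring B becomes a bicyclo[3.1.0]hexane); C9 (CH2 transfer); C4–C5 (Michael); C7=C11 (aldol).
- **Forward order:** 2-Methylcyclopent-2-en-1-one supplies C5, C6, C7, C8, C10 and C14. It takes up the isopropylidene group, then the lactate unit (C3, C4, C15), then the bridge carbon C9. One-electron oxidation expands the five-membered ring to ring B and joins C1–C2 as an acrylate. Ring A closes last.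
- **Stereochemistry:** C4 comes from (R)-lactic acid by self-regeneration of the stereocentre, and C5 is set in the same Michael step. C10 forms anti to the C5 substituent in the radical addition, and C3 by axial hydride attack. The side-chain centre comes from (R)-2-methylbutanoic acid.

Key step: step 6

Remark: LDA is taken as the commercial solution; C2 of 17 and 18 is epimerisable and is drawn with the carboxyl group equatorial.

Step 1
Reactants: 1 (R)-lactic acid; 2 pivalaldehyde
Product: 3 (2R,5R)-2-tert-butyl-5-methyl-1,3-dioxolan-4-one (cis)
Conditions: p-TsOH·H2O (cat.), pentane, reflux, Dean–Stark trap; crystallisation from pentane, −78 °C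
Reagents that add atoms: none
Why: Acid-catalysed acetalisation with azeotropic removal of water should favour the cis-2,5-disubstituted dioxolanone, so that the lactate centre sets the new acetal centre, and cold crystallisation should remove the trans isomer.

Step 2
Reactants: 4 2-methylcyclopent-2-en-1-one; 5 acetone
Product: 7 5-(2-hydroxypropan-2-yl)-2-methylcyclopent-2-en-1-one (racemic), via lithium cross-conjugated enolate 6 (not isolated)
Conditions: LDA, THF, −78 °C; acetone, −78 °C; aq. NH4Cl
Reagents that add atoms: none
Why: Kinetic deprotonation at the α' methylene gives the cross-conjugated enolate, whose aldol addition to acetone brings in C11–C13; the new stereocentre is racemic and is erased in step 3.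

Step 3
Reactants: 7 5-(2-hydroxypropan-2-yl)-2-methylcyclopent-2-en-1-one
Product: 9 2-methyl-5-(propan-2-ylidene)cyclopent-2-en-1-one, via tertiary mesylate 8 (not isolated)
Conditions: MsCl, Et3N, CH2Cl2, 0 °C; then DBU, 0 °C to rt
Reagents that add atoms: none
Why: Mesylation of the tertiary aldol through sulfene followed by E1cB elimination should give the conjugated tetrasubstituted alkene, with DBU also moving any isopropenyl isomer into conjugation.

Step 4
Reactants: 3 (2R,5R)-2-tert-butyl-5-methyl-1,3-dioxolan-4-one; 9 2-methyl-5-(propan-2-ylidene)cyclopent-2-en-1-one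
Product: 12 silyl dienol ether (2R,5S)-2-tert-butyl-5-methyl-5-[(1R)-2-methyl-4-(propan-2-ylidene)-3-(trimethylsilyloxy)cyclopent-2-en-1-yl]-1,3-dioxolan-4-one, via lithium enolate of the dioxolanone 10 (not isolated), via lithium dienolate Michael adduct 11 (not isolated)
Conditions: LDA, THF/DMPU, −78 °C; 9, −78 to −40 °C; Me3SiCl, −78 °C to rt
Reagents that add atoms: chlorotrimethylsilane, C[Si](C)(C)Cl
Why: Michael addition with O-silylation in the same flask: the enolate reacts anti to the tert-butyl group (self-regeneration of the stereocentre, C4 set with net retention), C5 should follow from a compact lithium-bridged approach in which the enone ring lies over the enolate C–O bond and its C-methyl group points away from the enolate methyl group, and Me3SiCl fixes the adduct regiospecifically as the C8=C10 silyl enol ether.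

Step 5
Reactants: 12 silyl dienol ether
Product: 13 siloxycyclopropane (2R,5S)-2-tert-butyl-5-methyl-5-[(1R,4R,5S)-5-methyl-2-(propan-2-ylidene)-1-(trimethylsilyloxy)bicyclo[3.1.0]hexan-4-yl]-1,3-dioxolan-4-one (CH2 bridge anti to the dioxolanone)
Conditions: Et2Zn (1.5 equiv), CH2I2 (1.5 equiv), CH2Cl2, 0 °C
Reagents that add atoms: diiodomethane, ICI
Why: Simmons–Smith cyclopropanation (Furukawa variant): the electrophilic zinc carbenoid should pick the electron-rich C8=C10 enol ether bond of the 2-siloxydiene over C7=C11 and add anti to the C5 substituent, and both new stereocentres are erased again in step 6.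

Step 6
Reactants: 13 siloxycyclopropane; 14 tert-butyl acrylate
Product: 16 tert-butyl 3-{(1R,2R)-2-[(2R,4S)-2-tert-butyl-4-methyl-5-oxo-1,3-dioxolan-4-yl]-1-methyl-5-oxo-4-(propan-2-ylidene)cyclohexyl}propanoate, via ring-expanded tertiary C10 radical 15 (not isolated)
Conditions: 14 (3 equiv), 9-mesityl-10-methylacridinium tetrafluoroborate (5 mol %), MeOH (5 equiv), MeCN (0.1 M), 450 nm LED, 25 °C, argon
Reagents that add atoms: none
Why: Single-electron oxidation of the 1-alkenyl-1-siloxycyclopropane by the excited acridinium salt gives a radical cation that loses Me3Si+ to methanol and breaks the zero-bridge bond C8–C10, so that the five-membered ring C5–C6–C7–C8–C10 takes up the bridge carbon C9 and becomes six-membered ring B, with the C8 carbonyl already conjugated to C7=C11 and a tertiary radical at C10 (15). This radical adds to tert-butyl acrylate (Giese addition), and the α-ester radical is reduced by the acridinyl radical and protonated by methanol, which closes a redox-neutral cycle. The closest known reaction types are the oxidative ring expansion of 1-siloxybicyclo[n.1.0]alkanes to cyclic β-keto radicals (Saegusa ring expansion with FeCl3 and its photoinduced electron-transfer variant) and the addition of such β-keto radicals to electron-poor alkenes. No ring is closed by bond formation: ring B arises by endocyclic β-scission, which should be preferred over scission of the outer bond C8–C9 because it gives a tertiary instead of a primary radical. The only new stereocentre, C10, is controlled by C5: allylic-type strain with the C10 methyl group turns the bulky dioxolanonyl group pseudoaxial, it screens one face of the planar radical, and the acrylate bonds anti to it, which is the relative configuration of a trans-decalin. Chemoselectivity rests on the siloxy(alkenyl)cyclopropane being by far the most easily oxidised group in 13 and on the nucleophilic radical preferring the unhindered acrylate terminus to its own tetrasubstituted enone.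

Step 7
Reactants: 16 Giese adduct
Product: 17 tert-butyl 4α-hydroxy-3,8-dioxoeudesm-7(11)-ene-2α-carboxylate
Conditions: KOtBu (1.5 equiv), THF, −20 to 0 °C; aq. NH4Cl
Reagents that add atoms: none
Why: Dieckmann condensation: under reversible deprotonation only attack of the C2 ester enolate on the activated acylal-type carbonyl C3 is driven forward, because loss of pivalaldehyde and formation of the stabilised β-keto ester enolate make it irreversible, and ring A can close only with C1 and C4 both equatorial on ring B, that is as the trans-decalin fixed in step 6.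

Step 8
Reactants: 17 β-keto ester
Product: 19 4α-hydroxyeudesm-7(11)-ene-3,8-dione (4S,5R,10R), via beta-keto acid 18 (not isolated)
Conditions: CF3CO2H/CH2Cl2 1:4, 0 °C to rt; then toluene, 80 °C
Reagents that add atoms: none
Why: Acidolysis of the tert-butyl ester and thermal decarboxylation of the β-keto acid remove the activating group at C2, the tertiary C4 alcohol being kept from ionisation by the adjacent carbonyl group.

Step 9
Reactants: 19 4α-hydroxyeudesm-7(11)-ene-3,8-dione
Product: 20 3β,4α-dihydroxyeudesm-7(11)-en-8-one (3S,4S,5R,10R)
Conditions: NaBH4, CH2Cl2/MeOH 1:1, −78 to −40 °C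
Reagents that add atoms: none
Why: Chemoselective borohydride reduction: at low temperature the saturated, inductively activated C3 ketone should react while the hindered tetrasubstituted enone does not, and axial attack from the α face, away from the axial C4 and C10 methyl groups, should give the equatorial 3β-alcohol.

Step 10
Reactants: 20 3β,4α-dihydroxyeudesm-7(11)-en-8-one; 21 (R)-2-methylbutanoic acid
Product: 22 4α-hydroxy-3β-[(2R)-2-methylbutanoyloxy]eudesm-7(11)-en-8-one
Conditions: DCC, DMAP (cat.), CH2Cl2, 0 °C to rt
Reagents that add atoms: none
Why: Steglich esterification should acylate only the secondary equatorial 3β-hydroxyl group, the tertiary C4 alcohol being inert here, and the mild carbodiimide activation should leave the α-stereocentre of the acid untouched.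

Step 11
Reactants: 22 4α-hydroxy-3β-[(2R)-2-methylbutanoyloxy]eudesm-7(11)-en-8-one
Product: 23 4α-acetoxy-3β-[(2R)-2-methylbutanoyloxy]eudesm-7(11)-en-8-one (target CNP0111007.1)
Conditions: Ac2O (3 equiv), Sc(OTf)3 (5 mol %), MeCN, −20 to 0 °C
Reagents that add atoms: acetic anhydride, CC(=O)OC(C)=O
Why: Lewis acid-catalysed acetylation with Sc(OTf)3 and Ac2O is a known way to esterify tertiary alcohols at low temperature without elimination, which the electron-withdrawing ester at C3 disfavours further.

**Compound list**
1 | (R)-lactic acid | C[C@@H](O)C(=O)O | starting material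
2 | pivalaldehyde | CC(C)(C)C=O | starting material
3 | (2R,5R)-2-tert-butyl-5-methyl-1,3-dioxolan-4-one | C[C@H]1O[C@@H](C(C)(C)C)OC1=O | intermediate
4 | 2-methylcyclopent-2-en-1-one | CC1=CCCC1=O | starting material
5 | acetone | CC(C)=O | starting material
6 | lithium cross-conjugated enolate of 4 | CC1=CCC=C1[O-].[Li+] | intermediate
7 | 5-(2-hydroxypropan-2-yl)-2-methylcyclopent-2-en-1-one (racemic) | CC1=CCC(C1=O)C(C)(C)O | intermediate
8 | tertiary mesylate of 7 (racemic) | CC1=CCC(C1=O)C(C)(C)OS(C)(=O)=O | intermediate
9 | 2-methyl-5-(propan-2-ylidene)cyclopent-2-en-1-one | CC1=CCC(=C(C)C)C1=O | intermediate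
10 | lithium enolate of 3 | CC1=C([O-])O[C@@H](O1)C(C)(C)C.[Li+] | intermediate
11 | lithium dienolate Michael adduct | C[C@]1(O[C@@H](C(C)(C)C)OC1=O)[C@@H]2CC(=C(C)C)C([O-])=C2C.[Li+] | intermediate
12 | silyl dienol ether | C[C@]1(O[C@@H](C(C)(C)C)OC1=O)[C@@H]2CC(=C(C)C)C(O[Si](C)(C)C)=C2C | intermediate
13 | siloxycyclopropane (1-siloxybicyclo[3.1.0]hexane) | C[C@]1(O[C@@H](C(C)(C)C)OC1=O)[C@@H]2CC(=C(C)C)[C@@]3(O[Si](C)(C)C)C[C@@]23C | intermediate
14 | tert-butyl acrylate | C=CC(=O)OC(C)(C)C | starting material
15 | ring-expanded tertiary C10 radical | C[C@]1(O[C@@H](C(C)(C)C)OC1=O)[C@@H]2CC(=C(C)C)C(=O)C[C]2C | intermediate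
16 | Giese adduct (ring B complete, C10 quaternary) | C[C@]1(O[C@@H](C(C)(C)C)OC1=O)[C@@H]2CC(=C(C)C)C(=O)C[C@@]2(C)CCC(=O)OC(C)(C)C | intermediate
17 | tert-butyl 4α-hydroxy-3,8-dioxoeudesm-7(11)-ene-2α-carboxylate | CC(C)(C)OC(=O)[C@@H]1C[C@]2(C)CC(=O)C(=C(C)C)C[C@H]2[C@](C)(O)C1=O | intermediate
18 | 4α-hydroxy-3,8-dioxoeudesm-7(11)-ene-2α-carboxylic acid | OC(=O)[C@@H]1C[C@]2(C)CC(=O)C(=C(C)C)C[C@H]2[C@](C)(O)C1=O | intermediate
19 | 4α-hydroxyeudesm-7(11)-ene-3,8-dione | O=C1CC[C@]2(C)CC(=O)C(=C(C)C)C[C@H]2[C@]1(C)O | intermediate
20 | 3β,4α-dihydroxyeudesm-7(11)-en-8-one | O[C@H]1CC[C@]2(C)CC(=O)C(=C(C)C)C[C@H]2[C@]1(C)O | intermediate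
21 | (R)-2-methylbutanoic acid | CC[C@@H](C)C(=O)O | starting material
22 | 4α-hydroxy-3β-[(2R)-2-methylbutanoyloxy]eudesm-7(11)-en-8-one | CC[C@@H](C)C(=O)O[C@H]1CC[C@]2(C)CC(=O)C(=C(C)C)C[C@H]2[C@]1(C)O | intermediate
23 | 4α-acetoxy-3β-[(2R)-2-methylbutanoyloxy]eudesm-7(11)-en-8-one | CC[C@@H](C)C(=O)O[C@H]1CC[C@]2(C)CC(=O)C(=C(C)C)C[C@H]2[C@]1(C)OC(C)=O | target

**Step count**
Total steps: 11. Longest linear sequence: 10 steps (steps 2–11, from 4).

**Steps most likely to fail**

**Step 6.**
- What may go wrong: back electron transfer or unselective oxidation may outrun cleavage of the C8–C10 bond. The hindered C10 radical may also be lost by hydrogen transfer (for example from the acetal C–H) before it meets the acrylate, and the acrylate may oligomerise.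
- Fallback (sets out from 13, returns at 16): the two events are separated. FeCl3 in DMF at 0 °C (Saegusa ring expansion) should turn 13 into the ring-expanded tertiary β-chloro ketone F1. This chloride then serves as an ordinary radical precursor: Bu3SnH is added slowly to F1 and an excess of 14 with Et3B/air in toluene at room temperature (tin hydride Giese reaction). This should give 16 with the same anti selectivity.

**Step 4.**
- What may go wrong: proton transfer from the doubly allylic ring methylene of 9 to the basic enolate, 1,2-addition, or poor facial selectivity at C5.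
- Fallback (sets out from 3, returns at 12): a non-basic Mukaiyama–Michael reaction through an open transition state. LDA and Me3SiCl should convert 3 into the silyl ketene acetal (2R)-2-tert-butyl-5-methyl-4-(trimethylsilyloxy)-1,3-dioxole F2. This is added to 9 with Me3SiOTf (cat.) in CH2Cl2 at −78 °C, and silyl transfer should deliver 12 directly.

**Step 7.**
- What may go wrong: enolisation of the C8 ketone may compete. That would lead to acylation at C9, aldol capture of the released aldehyde, or deconjugation of C7=C11 on quenching.
- Fallback (sets out from 16, returns at 19): the ketone is masked first. Lithium hexamethyldisilazide (1 equiv) and tert-butyldimethylsilyl chloride in THF/DMPU should give the C8 silyl dienol ether F3. LDA then forms only the ester enolate, and Dieckmann closure should give the silyl-protected β-keto ester F4. Wet CF3CO2H removes the silyl enol ether and the tert-butyl ester to give 18, which loses CO2 at 80 °C to give 19.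

**Further compounds**
F1 | step 6 | ring-expanded tertiary β-chloro ketone (10-chloro, chlorine anti to the dioxolanone) | C[C@]1(O[C@@H](C(C)(C)C)OC1=O)[C@@H]2CC(=C(C)C)C(=O)C[C@@]2(C)Cl
F2 | step 4 | (2R)-2-tert-butyl-5-methyl-4-(trimethylsilyloxy)-1,3-dioxole | CC1=C(O[Si](C)(C)C)O[C@@H](O1)C(C)(C)C
F3 | step 7 | C8 tert-butyldimethylsilyl dienol ether of 16 | C[C@]1(O[C@@H](C(C)(C)C)OC1=O)[C@@H]2CC(=C(C)C)C(O[Si](C)(C)C(C)(C)C)=C[C@@]2(C)CCC(=O)OC(C)(C)C
F4 | step 7 | C8 tert-butyldimethylsilyl dienol ether of 17 | CC(C)(C)OC(=O)[C@@H]1C[C@]2(C)C=C(O[Si](C)(C)C(C)(C)C)C(=C(C)C)C[C@H]2[C@](C)(O)C1=O
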